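Every percent of a charge has to stand somewhere, so the readings of a flask add up to 100 once nothing is hidden. I used that balance to decide whether the larch flask needed longer than 3.0 d.

| flask | solid substrate | remark | time |
|---|---|---|---|
| north-east | 0.0055 M | run made earlier |  |
| east | 0.53 M | run made earlier |  |
| ash | 0.0050 M |  | 3.0 d |
| maple | 0.015 M |  | 3.0 d |
| cedar | 0.040 M |  | 3.0 d |
| oak | 0.12 M |  | 3.0 d |
| larch | 0.40 M |  | 3.0 d |

- north-east (time / h: ring / %, open dimer / %, isomer of the product / %): 3.00: 17.9, 0.2, 1.5; 10.0: 42.5, 0, 11.1; 15.0: 50.1, 0, 17.9; 25.0: 55.1, 0, 30.4; 40.0: 56.2, 0, 39.4
- east (time / h: ring / %, open dimer / %, isomer of the product / %): 3.00: 1.3, 0, 0.1; 5.00: 1.9, 0.4, 0.4; 10.0: 5.6, 0, 0.8; 20.0: 14.8, 0.5, 4.3; 40.0: 32.0, 1.1, 13.9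

(standard deviation of a reading: 0.3 percentage points)

* share of ring in all that became ring or open dimer or isomer of the product for ash, maple, cedar, oak, larch, in this order
* how the row runs (falls all the way / hardly changes / rises all the way / falls, then rises / rises, then falls)

In the north-east run, ring gained 1.1 percentage points between 25.0 h and 40.0 h. Isomer of the product gained 9 points, which is more. The last reading left 4.40% of that charge unseen, and I sent this rest to the isomer. The share then equals the last ring reading:

plateau = 56.2%

I call this the plateau share, the percent of the charge standing as ring once its reading stops rising and conversion is through. That was my dilute end.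

For the concentrated end, I took the east run between its last two readings:

feed = 7.26 mM h⁻¹

solid lasts in larch = 55.1 h

mean age of its material at the end = 44.5 h

These are estimates from the gain of products in the east run. At that feed the solid in larch lasts less time than the 3.0 d allowed. The estimated mean age is also greater than the 40.0 h of the last north-east reading, where the share read 58.8%. So I put larch between the plateau and that share, and the four lower charges at the plateau. I left the charges and the time as they were.

The forecast gave 57.5%, 57.3%, 57%, 56.5% and 58%, a row that hardly changes, on the ground that “the branching barely depends on concentration”. Its value for ash stands 1.3 points above my plateau.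

The flasks gave 56.1%, 56.1%, 56.0%, 55.9% and 57.9%, a row that hardly changes.

    2 starting material ⇌ open dimer (K = 1.91 M⁻¹, k = 0.0127 M⁻¹ h⁻¹)
    starting material + ring ⇌ idle adduct, settled at all times (K = 1.09 M⁻¹)
    starting material → ring (k = 0.0777 h⁻¹)
    solid substrate ⇌ starting material, rate k4*(cs4 - [starting material]) while solid is left; crystals form when [starting material] > cs4 (solubility = 0.290 M, k = 0.0425 h⁻¹)
    ring ⇌ isomer of the product (K = 0.790, k = 0.0533 h⁻¹)

Ash ended with a share of 56.1%, close to the plateau share of 56.2% read in the north-east run. The level in ash is a balance, thermodynamic control in the usual term: ring holds there because isomer of the product returns to ring. Without that return, the share in ash was 5.77% against 56.1%. Larch, the second flask, had a share of 57.9% at 3.00 d and of 55.9% at 30.0 d, near the plateau. Without the return, the share in larch was 19.3% at 3.00 d.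

The readings come from a simulation for an exercise; the scatter is artificial.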